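Count amounts first. In the alder run Q stands flat at a mean 82.4% of its charge, so 17.6% of it was lost, less than the 1.4 equiv of D charged.

common to all: L 12 mol%

| run | Q | D | Z | remark | time |
|---|---|---|---|---|---|
| cedar | 0.25 M | 0.90 equiv | 2 equiv | run made earlier |  |
| alder | 0.25 M | 1.4 equiv | 2 equiv | run made earlier |  |
| elm | 0.50 M | 1.8 equiv | 2 equiv | run made earlier |  |
| flask | 0.25 M | 1.80 equiv | 2.00 equiv |  | 15 d |

| run | time / d | Q / % | X / % |
|---|---|---|---|
| cedar | 1.67 | 90.3 | 6.6 |
| cedar | 4.00 | 89.7 | 5.9 |
| cedar | 5.00 | 89.8 | 6.4 |
| cedar | 8.00 | 90.5 | 6.3 |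
| cedar | 10.0 | 90.6 | 6.2 |
| alder | 0.833 | 82.3 | 10.7 |
| alder | 2.50 | 82.8 | 11.5 |
| alder | 4.00 | 82.7 | 11.2 |
| alder | 6.00 | 81.9 | 11.3 |
| alder | 10.0 | 82.1 | 11.3 |
| elm | 0.625 | 73.9 | 16.7 |
| elm | 1.25 | 74.4 | 16.4 |
| elm | 2.50 | 74.7 | 16.2 |
| elm | 5.00 | 74.3 | 16.5 |
| elm | 10.0 | 74.1 | 16.7 |

(scatter of a reading: 0.3 percentage points)

- the reaction counts as stopped when no species that holds the Q changes by six tenths of a point or more over the second half of the time

* the state of affairs at 15 d: stopped, and by what, or still going (all of Q has reacted / forward and back rates have come level / no working catalyst is left / D has run out first / it is still moving)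
* conversion of Q at 15 d
* amount of X at 15 d, in percent of the Q charged
* amount of E at 15 d, in percent of the Q charged

Suppose, as my own reckoning, that each D is spent on one Q or one Z, and compare the two rates at one moment. Take both to use the same D and L, so that they stand as s[Z]/[Q], with s constant. Put the alder D not found on Q onto Z: this gives 4.88 for s, the selectivity factor, ln(fraction of Z left) over ln(fraction of Q left). With Z at 2.00 equiv, Z starts 9.76 times as fast as Q, and the comparison drifts toward Q as Z falls faster.

Now bracket the flask, where 1.80 equiv of D must cover Q lost plus Z lost. From above: with a fraction 0.7 of Q left, the D needed is 1.95 equiv, over the charge, so by this reckoning conversion stays below 30.0%. From below: with 75.0% of Q left, it needs 1.76 equiv, under the charge. A straight line between them puts the conversion at which the D needed meets the charge at 26.1%, my estimate, with D as the limiting reagent. Concentration cancels from s as supposed here, and the elm run, at twice the flask's Q and equal equivalents, last reads Q 74.1%, inside the bracket.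

The forecast gives 25.6% (22.5% to 28%), X 16.3% and E 9.3%, its centre above 25.0% and below 30.0%, but the end it names is this: forward and back rates have come level. Its words are “A mole-neutral equilibrium fits best”.

The flask ends thus: D has run out first, with 0% of the charged D left at 15.0 d, conversion 25.9%, X 16.6% and E 9.30%.

    Q + D + L → L + X (k = 0.0110 M⁻² s⁻¹)
    Z + D + L → L + J (k = 0.0540 M⁻² s⁻¹)
    X + L ⇌ E + L, rate k3*[L]*[X] forward; the back reaction follows from the equilibrium constant (K = 0.560, k = 0.00130 M⁻¹ s⁻¹)

Carry s over: the flask's Q left, 74%, gives Z left 23.0% of its charge, and the flask holds 23%. The neighbouring flask, with 1.20 equiv of Z, keeps 39% of its Q, so s gives Z left 0.995% of its charge and D needed 1.80 equiv, against 1.80 equiv charged; that neighbour holds Z 0.96% at conversion 61.2%.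

The runs were computed for an exercise.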